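**Retrosynthetic overview**
- The C5–allyl bond is made last. The target comes from a planar 5-methoxy oxocarbenium (2-methoxyphenoxenium) ion and allyltrimethylsilane, and a chiral IDPi counteranion chooses the face (sets C5).
- That ion comes from a 3a-methoxy dienone, which is a vinylogous ketal. The dienone comes from a formal [3+2] of (E)-isoelemicin with the monoketal of 2,5-dimethoxy-1,4-benzoquinone under a chiral IDPi Brønsted acid. This forms C3–C3a and C2–O1 and sets C3 and C2, the first stereocentres.
- The quinone monoketal comes from 2,4,5-trimethoxyphenol with PhI(OAc)2/MeOH. The 3a-methoxy group stores the oxidation level, so no protecting group and no second oxidation are needed.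
- Ring order: both six-membered rings are bought, and the phenol ring is dearomatised in step 1 and stays so. The dihydrofuran ring (step 2) is the only ring formed.

**Assumption:** 1, 3 and 7 are taken as catalogue compounds. The sense of induction of a new catalyst–substrate pair cannot be predicted, so the IDPi antipode needed is to be established in the first run (both are equally accessible).

**Catalysts** (metal-free imidodiphosphorimidates, each built from two BINOL units of like configuration):
- IDPi-1: 3,3′-substituents are 9,9-dimethylfluoren-2-yl and the N-sulfonyl group is C6F5SO2.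
- IDPi-2: 3,3′-substituents are 3,5-bis(trifluoromethyl)phenyl and the N-sulfonyl group is CF3SO2.

**Step 1**
Reactants: 1 2,4,5-trimethoxyphenol
Product: 2 2,4,4,5-tetramethoxycyclohexa-2,5-dien-1-one
Conditions: PhI(OAc)2 (1.05 equiv), MeOH, 0 °C, 20 min; aq. NaHCO3 wash, Et3N-deactivated SiO2
Reagents that add atoms: methanol, CO
Why: Oxidative dearomatisation of a 4-methoxyphenol with a trivalent iodine reagent (quinone monoketal synthesis), in which the phenol binds to iodine, PhI leaves in a two-electron oxidation, and methanol adds at the para carbon that already carries methoxy, the best stabilised cationic site; no stereocentre is formed.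

**Step 2**
Reactants: 2 2,4,4,5-tetramethoxycyclohexa-2,5-dien-1-one; 3 (E)-isoelemicin, 1,2,3-trimethoxy-5-[(1E)-prop-1-en-1-yl]benzene
Product: 6 (2S,3R,3aS)-3a,5-dimethoxy-3-methyl-2-(3,4,5-trimethoxyphenyl)-3,3a-dihydro-1-benzofuran-6(2H)-one, via methoxy oxocarbenium ion 4 (not isolated), via tetramethoxy ketal adduct 5 (not isolated)
Conditions: IDPi-1 (3 mol %, whichever enantiomer leads to (2S,3R)-6), 2 (1.2 equiv), CH2Cl2/toluene 1:1, −60 to −40 °C, 24 h; then THF/aq. NaOAc–AcOH buffer pH 5, 0 °C, 30 min
Reagents that add atoms: water, O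
Why: Proposed new method: an asymmetric counteranion-directed version of the acid-promoted quinone monoketal–propenylarene formal [3+2] cycloaddition (Büchi type), in which the confined strong acid ionises 2 to the contact ion pair of 4, the β-carbon of 3 attacks the methoxy-bearing C2 of 4 (the charged ring position para to the 5-methoxy group, the site used by 2-alkyl analogues, whereas C6 is switched off by the adjacent 5-methoxy group, and soft π-nucleophiles are known to add to the alkoxy-bearing ortho carbon of 2-alkoxyphenoxenium ions) with one alkene face exposed inside the chiral pocket (sets C3), the ring carbonyl oxygen closes on the benzylic carbon anti to the methyl group (sets C2, trans), the methanol released on ionisation caps C6 to give 5 and returns the proton, and buffered hydrolysis of this most labile ketal gives 6; the closest known reaction types are the racemic Brønsted or Lewis acid promoted [3+2] couplings of quinone monoketals with styrenes and the IDPi-catalysed enantioselective additions of styrenes to oxocarbenium ions; the C3a configuration (drawn for the aryl-endo approach) is erased in step 3, so a 3a-epimer is equally usable.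

**Step 3**
Reactants: 6 (2S,3R,3aS)-3a,5-dimethoxy-3-methyl-2-(3,4,5-trimethoxyphenyl)-3,3a-dihydro-1-benzofuran-6(2H)-one; 7 allyltrimethylsilane
Product: 9 (2S,3S,5R)-5-methoxy-3-methyl-5-(prop-2-en-1-yl)-2-(3,4,5-trimethoxyphenyl)-2,3-dihydro-1-benzofuran-6(5H)-one, via benzofuranyl oxocarbenium ion 8 (not isolated)
Conditions: IDPi-2 (2 mol %) of the handedness that delivers (5R)-9, 7 (2.0 equiv), toluene, −78 °C, 12 h; Et3N quench at −78 °C; work-up and SiO2 below 25 °C
Reagents that add atoms: allyltrimethylsilane, C=CC[Si](C)(C)C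
Why: Proposed new method: a catalyst-controlled Hosomi–Sakurai allylation of a phenoxenium-type oxocarbenium ion under silylium counteranion catalysis, in which the N-silylated IDPi formed in the flask removes the tertiary 3a-methoxy group of the vinylogous ketal MeO–C5=C4–C3a–OMe as MeOSiMe3 to give the planar ion pair of 8, 7 adds in the 1,2-mode usual for unsaturated acetals to C5 (C3a is shielded by the neighbouring methyl-bearing C3 and C7 is deactivated by O1) on the face left open by the chiral anion, syn to the remote C2 aryl group (sets 5R, C2 and C3 untouched), and transfer of the small silyl group back to the anion closes the cycle; the closest known reaction types are the IDPi-catalysed enantioselective allylation of acetal-derived oxocarbenium ions and the racemic trivalent-iodine-mediated allylation of 2-alkoxyarenols at the alkoxy-bearing ortho carbon; the low temperature and cold work-up keep the product from its aromatising retro-Claisen shift.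

**Compound list**
1 | 2,4,5-trimethoxyphenol | COc1cc(OC)c(OC)cc1O | starting material
2 | 2,4,4,5-tetramethoxycyclohexa-2,5-dien-1-one | COC1=CC(OC)(OC)C(OC)=CC1=O | intermediate
3 | (E)-isoelemicin, 1,2,3-trimethoxy-5-[(1E)-prop-1-en-1-yl]benzene | C/C=C/c1cc(OC)c(OC)c(OC)c1 | starting material
4 | (2,5-dimethoxy-4-oxocyclohexa-2,5-dien-1-ylidene)(methyl)oxonium, paired with the IDPi-1 anion | COC1=CC(=[O+]C)C(OC)=CC1=O | intermediate (not isolated)
5 | (2S,3R,3aS)-3a,5,6,6-tetramethoxy-3-methyl-2-(3,4,5-trimethoxyphenyl)-2,3,3a,6-tetrahydro-1-benzofuran | COC1=C[C@@]2(OC)[C@H](C)[C@@H](c3cc(OC)c(OC)c(OC)c3)OC2=CC1(OC)OC | intermediate (not isolated)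
6 | (2S,3R,3aS)-3a,5-dimethoxy-3-methyl-2-(3,4,5-trimethoxyphenyl)-3,3a-dihydro-1-benzofuran-6(2H)-one | COC1=C[C@@]2(OC)[C@H](C)[C@@H](c3cc(OC)c(OC)c(OC)c3)OC2=CC1=O | intermediate
7 | allyltrimethylsilane | C=CC[Si](C)(C)C | starting material
8 | [(2S,3S)-3-methyl-6-oxo-2-(3,4,5-trimethoxyphenyl)-2,3-dihydro-1-benzofuran-5(6H)-ylidene](methyl)oxonium, paired with the IDPi-2 anion | C[O+]=C1C=C2[C@H](C)[C@@H](c3cc(OC)c(OC)c(OC)c3)OC2=CC1=O | intermediate (not isolated)
9 | (2S,3S,5R)-5-methoxy-3-methyl-5-(prop-2-en-1-yl)-2-(3,4,5-trimethoxyphenyl)-2,3-dihydro-1-benzofuran-6(5H)-one | C=CC[C@@]1(OC)C=C2C(=CC1=O)O[C@H](c1cc(OC)c(OC)c(OC)c1)[C@H]2C | target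

**Total step count:** 3. **Longest linear sequence:** 3 (1 → 2 → 6 → 9).

**Steps most likely to fail**

1. **Step 2 (proposed new step).**
   - Risks: attack at C6–H of 4 would give an aromatic 4,5,7-trimethoxy dihydrobenzofuran. The benzylic carbon could close on carbon in the [5+2] mode. The enantioselectivity with an alkene that has no hydrogen-bond handle may be low.
   - Fallback, known chemistry: it sets out from 3 and replaces 2 by 2-(benzyloxy)-1,4-benzoquinone F1. F1 is made from commercial 2-(benzyloxy)phenol with (KO3S)2NO in aq. KH2PO4/acetone. The known chiral-titanium-promoted [3+2] of 2-alkoxyquinones with propenylarenes (TiCl4/Ti(OiPr)4 with a TADDOL ligand, CH2Cl2, −78 °C) gives (2S,3S)-6-(benzyloxy)-3-methyl-2-(3,4,5-trimethoxyphenyl)-2,3-dihydro-1-benzofuran-5-ol F2. MeI/K2CO3 in acetone gives the 5-methyl ether F3. H2 over Pd/C in EtOAc gives (2S,3S)-5-methoxy-3-methyl-2-(3,4,5-trimethoxyphenyl)-2,3-dihydro-1-benzofuran-6-ol F4. PhI(OAc)2 in MeOH at 0 °C gives the ortho-quinone monoketal F5. Under the conditions of step 3, F5 ionises to the same ion, so the fallback comes back to the route at 8 and hence at 9.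

2. **Step 3 (proposed new step).**
   - Risks: allylation at C3a or C7 instead of C5, proton loss from C3 of 8 leading to a benzofuran, annulation of the β-silyl cation onto the C6 oxygen, or weak facial control at a centre far from C2 and C3.
   - Fallback, known chemistry: it sets out from 6. Aqueous acid (TFA, MeCN/H2O, 0 °C) hydrolyses the vinylogous ketal to (2S,3S)-3-methyl-2-(3,4,5-trimethoxyphenyl)-2,3-dihydro-1-benzofuran-5,6-dione F6. The BINOL-catalysed asymmetric allylboration of ketones (allylB(OiPr)2, (S)-3,3′-dibromo-BINOL 15 mol %, toluene/PhCF3, −35 °C) then adds strictly 1,2 through a closed six-membered transition state. It attacks the C5 carbonyl because the C6 carbonyl is a deactivated vinylogous ester. This gives the (2S,3S,5R)-5-allyl-5-hydroxy dienone F7, whose C5 epimer is a diastereomer and can be removed by chromatography. Base-free O-methylation (MeOTf, 2,6-di-tert-butyl-4-methylpyridine, CH2Cl2, 0 °C) comes back to the route at 9. Base is avoided because the alkoxide of F7 would shift its allyl group to C3a by an anionic oxy-Cope rearrangement.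

3. **Step 1.**
   - Risks: hydrolysis of 2 to 2,5-dimethoxy-1,4-benzoquinone during isolation, or competing ortho ketal formation.
   - Fallback: it sets out from 1. MeI/K2CO3 gives 1,2,4,5-tetramethoxybenzene F8. Anodic oxidation (glassy carbon anode, KOH/MeOH, undivided cell, 0 °C) gives the symmetric quinone bisketal 1,3,3,4,6,6-hexamethoxycyclohexa-1,4-diene F9. Controlled monohydrolysis (aq. AcOH/THF, 0 °C; the two ketals are equivalent) comes back to the route at 2.

**Further compounds**
F1 | step 2 | 2-(benzyloxy)cyclohexa-2,5-diene-1,4-dione | O=C1C=CC(=O)C(OCc2ccccc2)=C1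
F2 | step 2 | (2S,3S)-6-(benzyloxy)-3-methyl-2-(3,4,5-trimethoxyphenyl)-2,3-dihydro-1-benzofuran-5-ol | Oc1cc2c(cc1OCc1ccccc1)O[C@H](c1cc(OC)c(OC)c(OC)c1)[C@H]2C
F3 | step 2 | (2S,3S)-6-(benzyloxy)-5-methoxy-3-methyl-2-(3,4,5-trimethoxyphenyl)-2,3-dihydro-1-benzofuran | COc1cc2c(cc1OCc1ccccc1)O[C@H](c1cc(OC)c(OC)c(OC)c1)[C@H]2C
F4 | step 2 | (2S,3S)-5-methoxy-3-methyl-2-(3,4,5-trimethoxyphenyl)-2,3-dihydro-1-benzofuran-6-ol | COc1cc2c(cc1O)O[C@H](c1cc(OC)c(OC)c(OC)c1)[C@H]2C
F5 | step 2 | (2S,3S)-5,5-dimethoxy-3-methyl-2-(3,4,5-trimethoxyphenyl)-2,3-dihydro-1-benzofuran-6(5H)-one | COC1(OC)C=C2C(=CC1=O)O[C@H](c1cc(OC)c(OC)c(OC)c1)[C@H]2C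
F6 | step 3 | (2S,3S)-3-methyl-2-(3,4,5-trimethoxyphenyl)-2,3-dihydro-1-benzofuran-5,6-dione | O=C1C=C2C(=CC1=O)O[C@H](c1cc(OC)c(OC)c(OC)c1)[C@H]2C
F7 | step 3 | (2S,3S,5R)-5-hydroxy-3-methyl-5-(prop-2-en-1-yl)-2-(3,4,5-trimethoxyphenyl)-2,3-dihydro-1-benzofuran-6(5H)-one | C=CC[C@@]1(O)C=C2C(=CC1=O)O[C@H](c1cc(OC)c(OC)c(OC)c1)[C@H]2C
F8 | step 1 | 1,2,4,5-tetramethoxybenzene | COc1cc(OC)c(OC)cc1OC
F9 | step 1 | 1,3,3,4,6,6-hexamethoxycyclohexa-1,4-diene | COC1=CC(OC)(OC)C(OC)=CC1(OC)OC
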